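**Retrosynthetic overview**
1. Open the pyranone at O1–C2 (aryl O–CH= bond) and then C2–C3; C2 leaves as a one-carbon unit (an isocyanide carbon), giving a C-prenylated pentahydroxydeoxybenzoin.
2. The O1–C2 bond decides 6- versus 8-prenyl: the ortho-OH next to the prenyl group is chelated to the ketone and becomes 5-OH; the other ortho-OH forms the C–O bond.
3. Cut the C-prenyl bond at the deoxybenzoin stage, where the two free ring CH positions are equivalent, giving prenyl bromide and 2,4,6,3',4'-pentahydroxydeoxybenzoin.
4. Cut the aryl–CO bond, giving phloroglucinol and 3,4-dihydroxyphenylacetic acid (Friedel–Crafts).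
5. Ring order: rings A and B are bought; ring C (the pyranone) is the only ring formed, and it is formed last; no protecting groups.

Assumption: the target has no stereocentre and no stereogenic double bond, so "single enantiomer" places no demand and no stereochemistry has to be set.

**Step 1**
Reactants: 1 phloroglucinol; 2 3,4-dihydroxyphenylacetic acid
Product: 3 2-(3,4-dihydroxyphenyl)-1-(2,4,6-trihydroxyphenyl)ethan-1-one
Conditions: BF3·OEt2 (solvent), 85 °C, 2 h, Ar; then 10% aq. NaOAc
Reagents that add atoms: none
Why: Friedel–Crafts C-acylation (Houben–Hoesch type) of phloroglucinol by the BF3-activated arylacetic acid; the three ring positions are equivalent, the first acyl group deactivates the ring against a second one, and water is the only by-product.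

**Step 2**
Reactants: 3 2-(3,4-dihydroxyphenyl)-1-(2,4,6-trihydroxyphenyl)ethan-1-one; 4 prenyl bromide
Product: 5 2-(3,4-dihydroxyphenyl)-1-[2,4,6-trihydroxy-3-(3-methylbut-2-en-1-yl)phenyl]ethan-1-one
Conditions: KOH (1.0 equiv), degassed H2O, 0 °C → rt, Ar, slow addition of 4 (1.0 equiv); chromatography, recovered 3 recycled
Reagents that add atoms: none
Why: Nuclear C-prenylation (ambident phenoxide C-alkylation in water) of the acylphloroglucinol monoanion, which is the most acidic site (pKa about 8, catechol about 9.5); the two free ring carbons of 3 are equivalent, so only one mono-C-prenyl isomer can form.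

**Step 3**
Reactants: 5 2-(3,4-dihydroxyphenyl)-1-[2,4,6-trihydroxy-3-(3-methylbut-2-en-1-yl)phenyl]ethan-1-one
Product: 8 6-prenylorobol, via aryl formimidate 6 (not isolated), via 2-anilinoisoflavanone 7 (not isolated)
Conditions: 2,6-Me2C6H3NC (1.5 equiv), (IPr)CuCl (5 mol%), KOt-Bu (5 mol%), 4 Å MS, 1,4-dioxane, 60 °C, Ar; then 10% aq. citric acid, rt
Reagents that add atoms: 2,6-dimethylphenyl isocyanide, [C-]#[N+]c1c(C)cccc1C
Why: Proposed new method: the isocyanide acts as a one-carbon, formyl-level lynchpin — the bulky (IPr)Cu–OAr (IPr = 1,3-bis(2,6-diisopropylphenyl)imidazol-2-ylidene) forms only at unchelated phenols, 1,1-insertion of the isocyanide into Cu–O and protonolysis gives the aryl formimidate 6 at the 6-OH (formimidates parked on the 4-OH and the catechol are unproductive, exchange between phenols and are hydrolysed at work-up), the ketone enol carbon then adds to the ArO–CH=N carbon in a six-membered Mannich-type closure to 7, and loss of 2,6-dimethylaniline aromatises the pyranone; the 2-OH next to the prenyl group is flanked on both sides and held in the buttressed OH···O=C chelate in this non-basic medium, so it neither takes the one-carbon unit nor closes the ring, which gives the 6-prenyl and not the 8-prenyl isoflavone; the closest known reaction types are copper-catalysed insertion of isocyanides into O–H bonds to give formimidates, isocyanides as C1 units with loss of amine in benzoxazole and benzimidazole synthesis, and the formamide-acetal (enaminone) ring closure of 2-hydroxydeoxybenzoins to isoflavones.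

**Compound list**
1 | phloroglucinol (benzene-1,3,5-triol) | Oc1cc(O)cc(O)c1 | starting material
2 | 3,4-dihydroxyphenylacetic acid | OC(=O)Cc1ccc(O)c(O)c1 | starting material
3 | 2-(3,4-dihydroxyphenyl)-1-(2,4,6-trihydroxyphenyl)ethan-1-one | O=C(Cc1ccc(O)c(O)c1)c1c(O)cc(O)cc1O | intermediate
4 | prenyl bromide (1-bromo-3-methylbut-2-ene) | CC(C)=CCBr | starting material
5 | 2-(3,4-dihydroxyphenyl)-1-[2,4,6-trihydroxy-3-(3-methylbut-2-en-1-yl)phenyl]ethan-1-one | CC(C)=CCc1c(O)cc(O)c(C(=O)Cc2ccc(O)c(O)c2)c1O | intermediate
6 | 2-[(3,4-dihydroxyphenyl)acetyl]-3,5-dihydroxy-4-(3-methylbut-2-en-1-yl)phenyl (E)-N-(2,6-dimethylphenyl)methanimidate (aryl formimidate; C=N drawn E, geometry of no consequence) | CC(C)=CCc1c(O)cc(O/C=N/c2c(C)cccc2C)c(C(=O)Cc3ccc(O)c(O)c3)c1O | intermediate (not isolated)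
7 | 3-(3,4-dihydroxyphenyl)-2-(2,6-dimethylanilino)-5,7-dihydroxy-6-(3-methylbut-2-en-1-yl)chroman-4-one (racemic mixture of diastereomers; C2 and C3 are not controlled and both centres vanish on elimination) | CC(C)=CCc1c(O)cc2OC(Nc3c(C)cccc3C)C(c4ccc(O)c(O)c4)C(=O)c2c1O | intermediate (not isolated)
8 | 6-prenylorobol, 3-(3,4-dihydroxyphenyl)-5,7-dihydroxy-6-(3-methylbut-2-en-1-yl)-4H-chromen-4-one (achiral) | CC(C)=CCc1c(O)cc2occ(-c3ccc(O)c(O)c3)c(=O)c2c1O | target

**Step count and risks**
Total steps: 3. Longest linear sequence: 3 (1 → 3 → 5 → 8).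

Steps most likely to fail:

1. Step 3 (the proposed new step). Copper may be held by the catechol, and formimidoyl groups may stay parked on the other phenols. If 7 opens by loss of the ring phenoxide instead of the aniline, the regiochemistry rests only on the chelation of the 2-OH, and some 8-prenyl isomer would form. The fallback uses known chemistry only: it sets out from 3 and comes back at 8, closing the ring before the prenyl group is present and then placing the prenyl group by cross-coupling. 3 is ring-closed with BF3·OEt2, DMF and MsCl at 70 °C to orobol F3. MOMCl and i-Pr2NEt in CH2Cl2 cap the three unchelated phenols to give 7,3',4'-tris-O-(methoxymethyl)orobol F4. Benzyltrimethylammonium dichloroiodate with CaCO3 in CH2Cl2–MeOH iodinates next to the free 5-OH to give the 6-iodo compound F5. Stille coupling with tributyl(3-methylbut-2-en-1-yl)stannane (Pd(PPh3)4, DMF, 90 °C) gives the 6-prenyl tris-MOM ether F6. HCl in MeOH at 40 °C removes the three MOM groups and gives 8.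

2. Step 2. Likely problems are a second prenylation, O-prenylation, or alkylation and air oxidation of the catechol; a yield of about 35–45% with recovered 3 is expected. The fallback sets out from 3 and comes back at 5. It replaces phenoxide alkylation by an acid-mediated Friedel–Crafts prenylation of the neutral polyphenol with 2-methylbut-3-en-2-ol and BF3·OEt2 (0.5 equiv) in dioxane at rt, stopped at partial conversion. The dimethylallyl cation attacks the most electron-rich ring carbon and no phenoxide is present, so O-alkylation is excluded. No new compound is made.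

3. Step 1. Likely problems are incomplete acylation or tar from the free catechol at 85 °C. The fallback sets out from 1 and comes back at 3 by a Houben–Hoesch reaction. 1 and bought 3,4-dihydroxyphenylacetonitrile F1 are treated with ZnCl2 and HCl gas in Et2O at 0 °C, which precipitates the ketiminium chloride F2. Boiling F2 in water gives 3.

**Further compounds**
F1 | step 1 | 3,4-dihydroxyphenylacetonitrile (bought) | N#CCc1ccc(O)c(O)c1
F2 | step 1 | 2-(3,4-dihydroxyphenyl)-1-(2,4,6-trihydroxyphenyl)ethan-1-iminium chloride | [NH2+]=C(Cc1ccc(O)c(O)c1)c1c(O)cc(O)cc1O.[Cl-]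
F0 | step 2 | none | none
F3 | step 3 | orobol, 3-(3,4-dihydroxyphenyl)-5,7-dihydroxy-4H-chromen-4-one | O=c1c(-c2ccc(O)c(O)c2)coc2cc(O)cc(O)c12
F4 | step 3 | 3-[3,4-bis(methoxymethoxy)phenyl]-5-hydroxy-7-(methoxymethoxy)-4H-chromen-4-one | COCOc1ccc(-c2coc3cc(OCOC)cc(O)c3c2=O)cc1OCOC
F5 | step 3 | 3-[3,4-bis(methoxymethoxy)phenyl]-5-hydroxy-6-iodo-7-(methoxymethoxy)-4H-chromen-4-one | COCOc1ccc(-c2coc3cc(OCOC)c(I)c(O)c3c2=O)cc1OCOC
F6 | step 3 | 3-[3,4-bis(methoxymethoxy)phenyl]-5-hydroxy-7-(methoxymethoxy)-6-(3-methylbut-2-en-1-yl)-4H-chromen-4-one | COCOc1ccc(-c2coc3cc(OCOC)c(CC=C(C)C)c(O)c3c2=O)cc1OCOC
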